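**Assumption:** the SMILES contains no stereocentre and no stereogenic double bond. The target is achiral, so there is no enantiomer to select and no step has to set configuration.

## Retrosynthetic overview

1. The last step is acid removal of three MOM groups from the fully assembled isoflavone.
2. Key disconnection: C3–C1′ and O1–C2 are cut together, so ring C does not exist before the key step. A σ-aryl radical from a 6-iodo-2H-chromene (rings B/D) adds to the α-carbon of an open-chain o-hydroxyaryl enaminone (ring A), and the pyranone closes in the same operation.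
3. The enaminone comes from an o-hydroxyacetophenone and DMF-DMA (which supplies C2). The C4–C4a bond comes from a photo-Fries shift in a symmetric aryl acetate, which fixes 6-prenyl over 8-prenyl.
4. The aryl acetate comes from resorcinol by MOM protection, lithiation/prenylation between the two oxygens, and meta C–H borylation/oxidation for the third oxygen.
5. The iodochromene comes from resorcinol by iodination and then prenal annulation. Ring order: A and B come from resorcinol, D (dimethylpyran) is formed first, and C (4-pyranone) is formed last.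

## Route

Step 1
Reactants: 1 resorcinol (benzene-1,3-diol)
Product: 2 1,3-bis(methoxymethoxy)benzene
Conditions: NaH (2.4 equiv), MOMCl (2.4 equiv), DMF, 0 °C → rt
Reagents that add atoms: chloromethyl methyl ether (MOMCl), COCCl
Why: Williamson-type acetal protection of both phenoxides; MOM is chosen because it directs the lithiation of step 2, survives base, borylation and light, and leaves under mild acid in step 9.

Step 2
Reactants: 2 1,3-bis(methoxymethoxy)benzene; 3 prenyl bromide (1-bromo-3-methylbut-2-ene)
Product: 5 1,3-bis(methoxymethoxy)-2-(3-methylbut-2-en-1-yl)benzene, via 2-lithio-1,3-bis(methoxymethoxy)benzene 4 (not isolated)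
Conditions: n-BuLi (1.1 equiv), THF, 0 °C → rt, 1 h; CuI (10 mol %), 3 (1.2 equiv), −78 °C → rt
Reagents that add atoms: n-butyllithium, [Li]CCCC (lithium in 4 only)
Why: Directed ortho-metalation: the C2–H between the two chelating OMOM groups is by far the most acidic, so 4 is the only aryllithium formed, and copper-catalysed SN2 allylation with 3 gives the linear prenyl arene.

Step 3
Reactants: 5 1,3-bis(methoxymethoxy)-2-(3-methylbut-2-en-1-yl)benzene; 6 acetic anhydride
Product: 9 3,5-bis(methoxymethoxy)-4-(3-methylbut-2-en-1-yl)phenyl acetate, via 2-[3,5-bis(methoxymethoxy)-4-(3-methylbut-2-en-1-yl)phenyl]-4,4,5,5-tetramethyl-1,3,2-dioxaborolane 7 (not isolated), via 3,5-bis(methoxymethoxy)-4-(3-methylbut-2-en-1-yl)phenol 8 (not isolated)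
Conditions: [Ir(OMe)(cod)]2 (1.5 mol %), dtbpy (3 mol %), B2pin2 (1.0 equiv), THF, 80 °C; then 30% H2O2, aq NaOH, 0 °C; aq Na2SO3; then 6 (3 equiv), 0 °C
Reagents that add atoms: bis(pinacolato)diboron, CC1(C)OB(B2OC(C)(C)C(C)(C)O2)OC1(C)C (Bpin in 7 only); hydrogen peroxide, OO (phenol oxygen)
Why: Sterically controlled iridium-catalysed C–H borylation reaches only C5–H, the one ring position without an ortho neighbour (the trisubstituted alkene is inert), basic peroxide turns C–B into C–O at the same carbon, sulfite removes excess peroxide so that no peracid can reach the prenyl group, and the phenoxide is acetylated in the aqueous base (Schotten–Baumann acylation).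

Step 4
Reactants: 9 3,5-bis(methoxymethoxy)-4-(3-methylbut-2-en-1-yl)phenyl acetate
Product: 10 1-[6-hydroxy-2,4-bis(methoxymethoxy)-3-(3-methylbut-2-en-1-yl)phenyl]ethan-1-one
Conditions: hν (254 nm, quartz), degassed cyclohexane (0.01 M), rt
Reagents that add atoms: none
Why: Photo-Fries rearrangement: homolysis of the ArO–C(O) bond gives a caged aryloxyl/acetyl radical pair that recombines at an ortho carbon; para is blocked by the prenyl group and both ortho positions are equivalent, so one ketone results, it is photostable through excited-state proton transfer, and its only free OH is the future O1, which fixes the prenyl group at C6.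

Step 5
Reactants: 1 resorcinol
Product: 11 4-iodobenzene-1,3-diol (4-iodoresorcinol)
Conditions: ICl (1.0 equiv), Et2O, 0 °C → rt
Reagents that add atoms: iodine monochloride, ClI
Why: Electrophilic aromatic iodination under non-basic conditions goes to C4 (para to one OH, ortho to the other) rather than to the crowded C2, and it is done before any alkene is present.

Step 6
Reactants: 11 4-iodobenzene-1,3-diol; 12 3-methylbut-2-enal (prenal)
Product: 13 6-iodo-2,2-dimethyl-2H-chromen-7-ol
Conditions: 12 (1.5 equiv), ethylenediammonium diacetate (20 mol %), toluene, reflux, Dean–Stark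
Reagents that add atoms: none
Why: Formal [3+3] chromene annulation (aldol-type attack of the ring carbon on prenal, loss of water to an o-quinone methide, oxa-6π electrocyclisation): iodine blocks C4, so C6 (para to the 3-OH, ortho to the 1-OH) reacts and only the hindered C2 competes, in line with resorcinol itself giving mainly the 7-hydroxychromene.

Step 7
Reactants: 13 6-iodo-2,2-dimethyl-2H-chromen-7-ol
Product: 14 6-iodo-7-(methoxymethoxy)-2,2-dimethyl-2H-chromene
Conditions: NaH (1.2 equiv), MOMCl (1.2 equiv), THF, 0 °C → rt
Reagents that add atoms: chloromethyl methyl ether (MOMCl), COCCl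
Why: Williamson-type MOM protection of the future 2′-OH, which would otherwise capture C2 in step 8 through a five-membered ring closure and give a 3-aroylbenzofuran instead of the isoflavone.

Step 8 (key step)
Reactants: 10 1-[6-hydroxy-2,4-bis(methoxymethoxy)-3-(3-methylbut-2-en-1-yl)phenyl]ethan-1-one; 15 N,N-dimethylformamide dimethyl acetal (DMF-DMA); 14 6-iodo-7-(methoxymethoxy)-2,2-dimethyl-2H-chromene
Product: 17 5,7-bis(methoxymethoxy)-3-[7-(methoxymethoxy)-2,2-dimethyl-2H-chromen-6-yl]-6-(3-methylbut-2-en-1-yl)-4H-chromen-4-one, via (E)-3-(dimethylamino)-1-[6-hydroxy-2,4-bis(methoxymethoxy)-3-(3-methylbut-2-en-1-yl)phenyl]prop-2-en-1-one 16 (not isolated)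
Conditions: 15 (3 equiv), toluene, 95 °C, 3 h, evaporate; then 14 (1.5 equiv), fac-Ir(ppy)3 (2 mol %), NaHCO3 (2 equiv), degassed MeCN (0.25 M), 450 nm LEDs, 30 °C
Reagents that add atoms: none
Why: Proposed new method: after the standard enaminone condensation, excited fac-Ir(ppy)3 (about −1.7 V vs SCE, and the only strong absorber at 450 nm) cleaves the C–I bond of 14, the σ-aryl radical adds to the electron-rich α-carbon of the push–pull alkene of 16 (0.25 M, so that addition outruns H abstraction and attack on the hindered chromene and prenyl C=C bonds), the resulting α-amino radical (about −1 V) is oxidised by Ir(IV) or carries a chain by abstracting iodine from 14, and the iminium carbon is trapped by the only free phenol with loss of dimethylamine, so that C3–C1′ and ring C arise in one redox-neutral operation; the closest known reaction type is the photoredox radical arylation/chromone annulation of o-hydroxyaryl enaminones with arenediazonium or arylsulfonium salts, together with the known photoredox activation of unactivated aryl iodides, and what is new is the electron-rich aryl iodide as radical source and the two free alkenes.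

Step 9
Reactants: 17 5,7-bis(methoxymethoxy)-3-[7-(methoxymethoxy)-2,2-dimethyl-2H-chromen-6-yl]-6-(3-methylbut-2-en-1-yl)-4H-chromen-4-one
Product: 18 Krausianone 2, 5,7-dihydroxy-3-(7-hydroxy-2,2-dimethyl-2H-chromen-6-yl)-6-(3-methylbut-2-en-1-yl)-4H-chromen-4-one
Conditions: HCl (1.25 M in MeOH), THF, 40 °C
Reagents that add atoms: none
Why: Acid-catalysed acetal exchange with methanol removes all three MOM groups (the 5-O-MOM next to the carbonyl first) under conditions too mild for chroman formation from the prenyl group, for addition to the chromene or for ring switching of the 2′-hydroxyisoflavone; no stereocentre is involved.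

## Compound list

1 | resorcinol (benzene-1,3-diol) | Oc1cccc(O)c1 | starting material
2 | 1,3-bis(methoxymethoxy)benzene | COCOc1cccc(OCOC)c1 | intermediate
3 | prenyl bromide (1-bromo-3-methylbut-2-ene) | CC(C)=CCBr | starting material
4 | 2-lithio-1,3-bis(methoxymethoxy)benzene | [Li]c1c(OCOC)cccc1OCOC | intermediate (not isolated)
5 | 1,3-bis(methoxymethoxy)-2-(3-methylbut-2-en-1-yl)benzene | COCOc1cccc(OCOC)c1CC=C(C)C | intermediate
6 | acetic anhydride | CC(=O)OC(C)=O | starting material
7 | 2-[3,5-bis(methoxymethoxy)-4-(3-methylbut-2-en-1-yl)phenyl]-4,4,5,5-tetramethyl-1,3,2-dioxaborolane | COCOc1cc(B2OC(C)(C)C(C)(C)O2)cc(OCOC)c1CC=C(C)C | intermediate (not isolated)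
8 | 3,5-bis(methoxymethoxy)-4-(3-methylbut-2-en-1-yl)phenol | COCOc1cc(O)cc(OCOC)c1CC=C(C)C | intermediate (not isolated)
9 | 3,5-bis(methoxymethoxy)-4-(3-methylbut-2-en-1-yl)phenyl acetate | CC(=O)Oc1cc(OCOC)c(CC=C(C)C)c(OCOC)c1 | intermediate
10 | 1-[6-hydroxy-2,4-bis(methoxymethoxy)-3-(3-methylbut-2-en-1-yl)phenyl]ethan-1-one | CC(=O)c1c(O)cc(OCOC)c(CC=C(C)C)c1OCOC | intermediate
11 | 4-iodobenzene-1,3-diol | Oc1ccc(I)c(O)c1 | intermediate
12 | 3-methylbut-2-enal (prenal) | CC(C)=CC=O | starting material
13 | 6-iodo-2,2-dimethyl-2H-chromen-7-ol | CC1(C)C=Cc2cc(I)c(O)cc2O1 | intermediate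
14 | 6-iodo-7-(methoxymethoxy)-2,2-dimethyl-2H-chromene | CC1(C)C=Cc2cc(I)c(OCOC)cc2O1 | intermediate
15 | N,N-dimethylformamide dimethyl acetal | COC(OC)N(C)C | starting material
16 | (E)-3-(dimethylamino)-1-[6-hydroxy-2,4-bis(methoxymethoxy)-3-(3-methylbut-2-en-1-yl)phenyl]prop-2-en-1-one | CN(C)/C=C/C(=O)c1c(O)cc(OCOC)c(CC=C(C)C)c1OCOC | intermediate (not isolated)
17 | 5,7-bis(methoxymethoxy)-3-[7-(methoxymethoxy)-2,2-dimethyl-2H-chromen-6-yl]-6-(3-methylbut-2-en-1-yl)-4H-chromen-4-one | COCOc1cc2occ(-c3cc4C=CC(C)(C)Oc4cc3OCOC)c(=O)c2c(OCOC)c1CC=C(C)C | intermediate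
18 | Krausianone 2 (achiral) | CC(C)=CCc1c(O)cc2occ(-c3cc4c(cc3O)OC(C)(C)C=C4)c(=O)c2c1O | target

## Step count and risks

Total step count: 9.
Longest linear sequence: 6 (steps 1, 2, 3, 4, 8, 9). The second branch (steps 5, 6, 7) joins at step 8.

**Step 8 (highest risk).**
- Risks: the electron-rich iodide may be reduced slowly, the aryl radical may abstract hydrogen, and it may add to the alkenes.
- The fallback sets out from 10 and 14 and comes back to the route at 17.
- Ketone 10 is converted with KOt-Bu (3.5 equiv) in DMSO into its phenolate–enolate dianion and irradiated (365 nm) with 14.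
- In this photostimulated SRN1 chain the same aryl radical is caught by an enolate carbon at close to the diffusion limit. The product radical anion then passes its electron to the next molecule of 14.
- This gives the deoxybenzoin 1-[6-hydroxy-2,4-bis(methoxymethoxy)-3-(3-methylbut-2-en-1-yl)phenyl]-2-[7-(methoxymethoxy)-2,2-dimethyl-2H-chromen-6-yl]ethan-1-one F1.
- Heating F1 with 15 in toluene (95 °C) gives the α-aryl enaminone 3-(dimethylamino)-1-[6-hydroxy-2,4-bis(methoxymethoxy)-3-(3-methylbut-2-en-1-yl)phenyl]-2-[7-(methoxymethoxy)-2,2-dimethyl-2H-chromen-6-yl]prop-2-en-1-one F2, which closes to 17 with loss of dimethylamine.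
- C3–C1′ is still made by a radical, but on an anionic acceptor and with C2 added afterwards. The cost is one more step.

**Step 4.**
- Risks: low conversion through inner filtering by the product, escape of the radical pair back to the phenol, and side photochemistry of the prenyl arene.
- The fallback sets out from 8 (isolated by leaving 6 out of step 3) and comes back to the route at 10.
- Magnesium-templated ortho-formylation (MgCl2, Et3N, paraformaldehyde, MeCN, reflux) gives 6-hydroxy-2,4-bis(methoxymethoxy)-3-(3-methylbut-2-en-1-yl)benzaldehyde F3.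
- MeMgBr (2.2 equiv, THF, 0 °C) gives 2-(1-hydroxyethyl)-3,5-bis(methoxymethoxy)-4-(3-methylbut-2-en-1-yl)phenol F4 (racemic; the centre is lost in the next operation).
- MnO2 (CH2Cl2, rt) oxidises F4 to 10.
- The symmetry of 8 gives the same regiochemical outcome by a purely ionic path.

**Step 6.**
- Risks: moderate yield, angular isomers from attack at C2, and loss of iodine on heating.
- The fallback sets out from 1 and comes back to the route at 13.
- Friedel–Crafts acylation/oxa-Michael annulation of 1 with 3-methylbut-2-enoic acid (MeSO3H, P2O5, 70 °C) gives the linear 7-hydroxy-2,2-dimethylchroman-4-one F5.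
- ICl in AcOH iodinates the less hindered position ortho to the OH and gives 7-hydroxy-6-iodo-2,2-dimethylchroman-4-one F6.
- NaBH4 (THF–MeOH) gives 6-iodo-2,2-dimethylchromane-4,7-diol F7 (racemic; the centre is lost on dehydration).
- Catalytic p-TsOH in warm toluene dehydrates this p-hydroxybenzylic alcohol to 13.
- In this version the pyran ring is built without a quinone methide, and the alkene appears only after the iodination.

## Further compounds

F1 | step 8 | 1-[6-hydroxy-2,4-bis(methoxymethoxy)-3-(3-methylbut-2-en-1-yl)phenyl]-2-[7-(methoxymethoxy)-2,2-dimethyl-2H-chromen-6-yl]ethan-1-one | O=C(Cc1cc2c(cc1OCOC)OC(C)(C)C=C2)c1c(O)cc(OCOC)c(CC=C(C)C)c1OCOC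
F2 | step 8 | 3-(dimethylamino)-1-[6-hydroxy-2,4-bis(methoxymethoxy)-3-(3-methylbut-2-en-1-yl)phenyl]-2-[7-(methoxymethoxy)-2,2-dimethyl-2H-chromen-6-yl]prop-2-en-1-one (E/Z not fixed) | CN(C)C=C(c1cc2c(cc1OCOC)OC(C)(C)C=C2)C(=O)c1c(O)cc(OCOC)c(CC=C(C)C)c1OCOC
F3 | step 4 | 6-hydroxy-2,4-bis(methoxymethoxy)-3-(3-methylbut-2-en-1-yl)benzaldehyde | O=Cc1c(O)cc(OCOC)c(CC=C(C)C)c1OCOC
F4 | step 4 | 2-(1-hydroxyethyl)-3,5-bis(methoxymethoxy)-4-(3-methylbut-2-en-1-yl)phenol (racemic) | CC(O)c1c(O)cc(OCOC)c(CC=C(C)C)c1OCOC
F5 | step 6 | 7-hydroxy-2,2-dimethylchroman-4-one | CC1(C)CC(=O)c2ccc(O)cc2O1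
F6 | step 6 | 7-hydroxy-6-iodo-2,2-dimethylchroman-4-one | CC1(C)CC(=O)c2cc(I)c(O)cc2O1
F7 | step 6 | 6-iodo-2,2-dimethylchromane-4,7-diol (racemic) | CC1(C)CC(O)c2cc(I)c(O)cc2O1
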